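**Plan**
- Retrosynthesis: the lactone C3–CH2(aryl) bond is cut first (enolate alkylation). In the left half the aryl ether bond O1–C7a and the C2–C3 bond are cut together, after the C3 hydroxymethyl group is read as a cleaved (E)-propenyl group. In the right half the C4–C7' bond is cut (aldol) and the lactone is opened to a succinate.
- Enabling feature: in the dihydrofuran ring C2 is a benzylic carbon bearing O1, and C3 sits on arene carbon C3a next to C7a. O1–C2–C3 is therefore the 1,2-diaryl homoallylic alkoxide that a [2,3]-Wittig shift of a benzyl (Z)-3-arylallyl ether delivers, one 5-exo step away from a C7a–F bond that has no ortho hydrogen (C7 carries OMe).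
- Forward: benzyl propargyl ether, Sonogashira coupling and semihydrogenation give the Z-allyl ether; the cascade closes the dihydrofuran ring; the lactone ring arises from an anti-aldol adduct by reductive auxiliary removal; alkylation joins the halves; ozonolysis/reduction and desilylation finish.
- Stereochemistry: C2/C3 of the dihydrobenzofuran come from (R)-but-3-yn-2-ol (1,3-chirality transfer, Z geometry); lactone C4 and C7' from (R)-4-benzyl-1,3-oxazolidin-2-one; lactone C3 from trans-selective alkylation.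

Key step: step 8

Remark: atom numbers are those of 2,3-dihydro-1-benzofuran and of oxolan-2-one, and C7' is the carbinol carbon; the MgCl2-catalysed aldol is assumed to follow the usual chelated-enolate facial sense, which is why the (R)-auxiliary is used.

**Step 1**
Reactants: 1 vanillin (4-hydroxy-3-methoxybenzaldehyde)
Product: 2 3-methoxy-4-(triisopropylsilyloxy)benzaldehyde
Conditions: iPr3SiCl, imidazole, DMF, rt
Reagents that add atoms: triisopropylsilyl chloride, CC(C)[Si](Cl)(C(C)C)C(C)C
Why: Imidazole-promoted silylation of the phenol gives an aryl silyl ether that should survive organolithium, hydride and enolate steps and fall to fluoride at the end.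

**Step 2**
Reactants: 2 3-methoxy-4-(triisopropylsilyloxy)benzaldehyde
Product: 3 [3-methoxy-4-(triisopropylsilyloxy)phenyl]methanol
Conditions: NaBH4, MeOH, 0 °C
Reagents that add atoms: none
Why: Borohydride reduction of an aromatic aldehyde to the benzylic alcohol; no stereocentre is formed.

**Step 3**
Reactants: 3 [3-methoxy-4-(triisopropylsilyloxy)phenyl]methanol
Product: 4 3-methoxy-4-(triisopropylsilyloxy)benzyl bromide
Conditions: CBr4, PPh3, CH2Cl2, 0 °C (used crude)
Reagents that add atoms: carbon tetrabromide, BrC(Br)(Br)Br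
Why: The Appel reaction converts the electron-rich benzylic alcohol to the bromide under neutral conditions that leave the aryl silyl ether intact.

**Step 4**
Reactants: 4 3-methoxy-4-(triisopropylsilyloxy)benzyl bromide; 5 (R)-but-3-yn-2-ol
Product: 6 (R)-but-3-yn-2-yl 3-methoxy-4-(triisopropylsilyloxy)benzyl ether
Conditions: NaH, Bu4NI (cat.), THF, 0 °C to rt
Reagents that add atoms: none
Why: Williamson ether synthesis; the alkoxide of 5 attacks the benzylic carbon, so the carbinol configuration of 5 is untouched.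

**Step 5**
Reactants: 7 (4-fluoro-3-methoxyphenyl)methanol
Product: 9 (3-bromo-4-fluoro-5-methoxyphenyl)methanol, via bis-borylated arene 8 (not isolated)
Conditions: [Ir(OMe)(cod)]2 (cat.), 4,4'-di-tert-butyl-2,2'-bipyridine, B2pin2, THF, 80 °C; then CuBr2, MeOH/H2O, 80 °C
Reagents that add atoms: copper dibromide, Br[Cu]Br
Why: Sterically controlled iridium-catalysed arene C–H borylation should occur at the only C–H whose ortho neighbours are H and F (the alcohol is borylated on oxygen in the flask), and copper-mediated bromodeboronation then places bromine on that carbon.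

**Step 6**
Reactants: 9 (3-bromo-4-fluoro-5-methoxyphenyl)methanol; 6 (R)-but-3-yn-2-yl 3-methoxy-4-(triisopropylsilyloxy)benzyl ether
Product: 10 [4-fluoro-3-methoxy-5-[(3R)-3-{[3-methoxy-4-(triisopropylsilyloxy)benzyl]oxy}but-1-yn-1-yl]phenyl]methanol
Conditions: Pd(PPh3)2Cl2 (cat.), CuI (cat.), Et3N, DMF, 70 °C
Reagents that add atoms: none
Why: Sonogashira coupling of the aryl bromide with the terminal alkyne; the aryl fluoride and the free benzylic alcohol are inert.

**Step 7**
Reactants: 10 the arylalkyne above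
Product: 11 [4-fluoro-3-methoxy-5-[(1Z,3R)-3-{[3-methoxy-4-(triisopropylsilyloxy)benzyl]oxy}but-1-en-1-yl]phenyl]methanol
Conditions: H2 (1 atm), Pd/CaCO3 poisoned with Pb(OAc)2, quinoline, EtOAc, rt
Reagents that add atoms: none
Why: Lindlar-type cis-semihydrogenation of the arylalkyne gives the Z-alkene on which syn selectivity and chirality transfer in step 8 depend.

**Step 8**
Reactants: 11 the (1Z,3R)-allyl benzyl ether above
Product: 13 [(2S,3S)-7-methoxy-2-[3-methoxy-4-(triisopropylsilyloxy)phenyl]-3-[(1E)-prop-1-en-1-yl]-2,3-dihydro-1-benzofuran-5-yl]methanol, via dilithium homoallylic dialkoxide 12 (not isolated)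
Conditions: n-BuLi (2.2 equiv), THF, −78 °C; then KN(SiMe3)2 (1.1 equiv), DMPU, −78 to 50 °C; H2O
Reagents that add atoms: none
Why: After the primary alcohol is converted to its lithium alkoxide, the second equivalent of base metalates the only OCH2Ar position, and the α-oxybenzyl carbanion undergoes a suprafacial [2,3]-Wittig shift through a five-membered envelope transition state that forms C2–C3, breaks the allylic C–O bond and unveils the C2 alkoxide; paired with potassium in THF/DMPU this alkoxide displaces the fluoride on the neighbouring arene carbon C7a by addition–elimination. The closest known reaction types are the [2,3]-Wittig rearrangement of (Z)-α-methylallyl benzyl ethers with 1,3-chirality transfer and the base-mediated cyclisation of 2-(2-fluoroaryl)ethanol alkoxides to 2,3-dihydrobenzofurans. The dihydrofuran ring closes in a 5-exo-trig mode: O1 attacks C7a and the charge is taken up outside the new ring on C7 and C5 before fluoride leaves. C3 is set by transfer of the (R)-carbinol centre, because A(1,3) strain in the Z-alkene holds the allylic hydrogen in the alkene plane and the methyl group away from the forming bond, so the new bond forms on the face from which oxygen departs and an E-propenyl group results; C2 is set by the Z geometry with the aryl group exo in the envelope, which should give the syn alkoxide and hence the trans-2,3 ring. The step needs site-selective metalation, a [2,3] in preference to a [1,2] shift, and ring closure by the secondary alkoxide only: the lithium alkoxide of the primary alcohol deactivates its own CH2, the tertiary allylic C–H is hindered, the fluorine has no ortho hydrogen so no aryne can form, the low temperature favours the concerted shift, and only the C2 alkoxide can reach C7a.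

**Step 9**
Reactants: 13 the dihydrobenzofuranyl methanol above
Product: 14 (2S,3S)-5-(bromomethyl)-7-methoxy-2-[3-methoxy-4-(triisopropylsilyloxy)phenyl]-3-[(1E)-prop-1-en-1-yl]-2,3-dihydro-1-benzofuran
Conditions: CBr4, PPh3, CH2Cl2, 0 °C (used at once)
Reagents that add atoms: carbon tetrabromide, BrC(Br)(Br)Br
Why: The Appel reaction on the only free hydroxyl gives the benzylic bromide under neutral conditions that leave the propenyl group, the benzylic aryl ether and the silyl ether untouched.

**Step 10**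
Reactants: 15 (R)-4-benzyl-1,3-oxazolidin-2-one; 16 methyl 4-chloro-4-oxobutanoate
Product: 17 methyl 4-[(4R)-4-benzyl-2-oxo-1,3-oxazolidin-3-yl]-4-oxobutanoate
Conditions: n-BuLi, THF, −78 °C; then 16
Reagents that add atoms: none
Why: N-Acylation of the lithiated oxazolidinone by the acid chloride installs the chiral auxiliary on the succinate unit.

**Step 11**
Reactants: 17 the succinyl imide above; 2 3-methoxy-4-(triisopropylsilyloxy)benzaldehyde
Product: 19 methyl (3S)-4-[(4R)-4-benzyl-2-oxo-1,3-oxazolidin-3-yl]-3-[(R)-hydroxy[3-methoxy-4-(triisopropylsilyloxy)phenyl]methyl]-4-oxobutanoate, via aldol trimethylsilyl ether 18 (not isolated)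
Conditions: MgCl2 (cat.), Et3N, Me3SiCl, EtOAc, rt; then 1 M HCl, THF, 0 °C (brief)
Reagents that add atoms: none
Why: Magnesium halide-catalysed direct anti-aldol reaction of an N-acyloxazolidinone with an aromatic aldehyde: soft enolisation gives the chelated Z-enolate, which should be attacked on the face away from the benzyl group through a boat-like transition state and trapped by silylation, setting the future lactone C4 and C7' in the anti relationship before mild acid removes the trimethylsilyl group.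

**Step 12**
Reactants: 19 the anti-aldol adduct above
Product: 20 methyl (3S)-4-[(4R)-4-benzyl-2-oxo-1,3-oxazolidin-3-yl]-3-[(R)-(tert-butyldimethylsilyloxy)[3-methoxy-4-(triisopropylsilyloxy)phenyl]methyl]-4-oxobutanoate
Conditions: t-BuMe2SiOTf, 2,6-lutidine, CH2Cl2, −78 to 0 °C
Reagents that add atoms: tert-butyldimethylsilyl triflate, CC(C)(C)[Si](C)(C)OS(=O)(=O)C(F)(F)F
Why: Silylation of the hindered benzylic alcohol with the silyl triflate blocks lactonisation through this oxygen and protects it during the enolate step.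

**Step 13**
Reactants: 20 the silyl ether above
Product: 22 (4R)-4-[(R)-(tert-butyldimethylsilyloxy)[3-methoxy-4-(triisopropylsilyloxy)phenyl]methyl]oxolan-2-one, via hydroxy ester 21 (not isolated)
Conditions: NaBH4, THF/H2O, 0 °C to rt; then PPTS (cat.), CH2Cl2, rt
Reagents that add atoms: none
Why: Borohydride in aqueous THF reductively cleaves the exocyclic imide carbonyl to the primary alcohol while sparing the methyl ester, and the γ-hydroxy ester lactonises under mild acid; neither stereocentre is touched.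

**Step 14**
Reactants: 22 the lactone above; 14 the benzylic bromide from step 9
Product: 23 (3R,4R)-4-[(R)-(tert-butyldimethylsilyloxy)[3-methoxy-4-(triisopropylsilyloxy)phenyl]methyl]-3-({(2S,3S)-7-methoxy-2-[3-methoxy-4-(triisopropylsilyloxy)phenyl]-3-[(1E)-prop-1-en-1-yl]-2,3-dihydro-1-benzofuran-5-yl}methyl)oxolan-2-one
Conditions: LiN(SiMe3)2, THF, −78 °C; then 14, DMPU, −78 to −40 °C
Reagents that add atoms: none
Why: Alkylation of the lactone lithium enolate by the benzylic bromide should occur anti to the bulky C4 substituent, giving the trans-3,4-disubstituted lactone (C3 R), as is usual for 4-substituted butyrolactones.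

**Step 15**
Reactants: 23 the coupled lactone above
Product: 25 (3R,4R)-4-[(R)-(tert-butyldimethylsilyloxy)[3-methoxy-4-(triisopropylsilyloxy)phenyl]methyl]-3-({(2S,3R)-3-(hydroxymethyl)-7-methoxy-2-[3-methoxy-4-(triisopropylsilyloxy)phenyl]-2,3-dihydro-1-benzofuran-5-yl}methyl)oxolan-2-one, via ozonide 24 (not isolated)
Conditions: O3 (to first excess), CH2Cl2, −78 °C; then NaBH4, MeOH, −78 to 0 °C
Reagents that add atoms: ozone, [O-][O+]=O
Why: Ozonolysis of the only alkene followed by borohydride reduction of the ozonide turns the propenyl helper into the hydroxymethyl group; cold hydride delivery should outrun epimerisation of the α-aryl aldehyde and spare the lactone.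

**Step 16**
Reactants: 25 the tris-silyl ether above
Product: 26 (3R,4R)-4-[(R)-hydroxy(4-hydroxy-3-methoxyphenyl)methyl]-3-{[(2S,3R)-2-(4-hydroxy-3-methoxyphenyl)-3-(hydroxymethyl)-7-methoxy-2,3-dihydro-1-benzofuran-5-yl]methyl}oxolan-2-one (CNP0233460.1)
Conditions: Bu4NF, AcOH, THF, 0 °C to rt
Reagents that add atoms: none
Why: Buffered fluoride cleaves the two aryl triisopropylsilyl ethers and the benzylic tert-butyldimethylsilyl ether, while acetic acid suppresses the phenoxide and alkoxide that could cause quinone methide formation or translactonisation.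

**Compound list**
1 | vanillin | COc1cc(C=O)ccc1O | starting material
2 | 3-methoxy-4-(triisopropylsilyloxy)benzaldehyde | COc1cc(C=O)ccc1O[Si](C(C)C)(C(C)C)C(C)C | intermediate
3 | [3-methoxy-4-(triisopropylsilyloxy)phenyl]methanol | COc1cc(CO)ccc1O[Si](C(C)C)(C(C)C)C(C)C | intermediate
4 | 3-methoxy-4-(triisopropylsilyloxy)benzyl bromide | COc1cc(CBr)ccc1O[Si](C(C)C)(C(C)C)C(C)C | intermediate
5 | (R)-but-3-yn-2-ol | C[C@@H](O)C#C | starting material
6 | (R)-but-3-yn-2-yl 3-methoxy-4-(triisopropylsilyloxy)benzyl ether | C[C@@H](OCc1ccc(O[Si](C(C)C)(C(C)C)C(C)C)c(OC)c1)C#C | intermediate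
7 | (4-fluoro-3-methoxyphenyl)methanol | COc1cc(CO)ccc1F | starting material
8 | 2-[2-fluoro-3-methoxy-5-({[(4,4,5,5-tetramethyl-1,3,2-dioxaborolan-2-yl)]oxy}methyl)phenyl]-4,4,5,5-tetramethyl-1,3,2-dioxaborolane | COc1cc(COB2OC(C)(C)C(C)(C)O2)cc(B2OC(C)(C)C(C)(C)O2)c1F | intermediate (not isolated)
9 | (3-bromo-4-fluoro-5-methoxyphenyl)methanol | COc1cc(CO)cc(Br)c1F | intermediate
10 | [4-fluoro-3-methoxy-5-[(3R)-3-{[3-methoxy-4-(triisopropylsilyloxy)benzyl]oxy}but-1-yn-1-yl]phenyl]methanol | C[C@@H](OCc1ccc(O[Si](C(C)C)(C(C)C)C(C)C)c(OC)c1)C#Cc1cc(CO)cc(OC)c1F | intermediate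
11 | [4-fluoro-3-methoxy-5-[(1Z,3R)-3-{[3-methoxy-4-(triisopropylsilyloxy)benzyl]oxy}but-1-en-1-yl]phenyl]methanol | C[C@@H](OCc1ccc(O[Si](C(C)C)(C(C)C)C(C)C)c(OC)c1)/C=C\c1cc(CO)cc(OC)c1F | intermediate
12 | dilithium (1S,2S,3E)-2-[2-fluoro-3-methoxy-5-(oxidomethyl)phenyl]-1-[3-methoxy-4-(triisopropylsilyloxy)phenyl]pent-3-en-1-olate | COc1cc([C@@H]([O-])[C@@H](/C=C/C)c2cc(C[O-])cc(OC)c2F)ccc1O[Si](C(C)C)(C(C)C)C(C)C.[Li+].[Li+] | intermediate (not isolated)
13 | [(2S,3S)-7-methoxy-2-[3-methoxy-4-(triisopropylsilyloxy)phenyl]-3-[(1E)-prop-1-en-1-yl]-2,3-dihydro-1-benzofuran-5-yl]methanol | COc1cc([C@H]2Oc3c(OC)cc(CO)cc3[C@@H]2/C=C/C)ccc1O[Si](C(C)C)(C(C)C)C(C)C | intermediate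
14 | (2S,3S)-5-(bromomethyl)-7-methoxy-2-[3-methoxy-4-(triisopropylsilyloxy)phenyl]-3-[(1E)-prop-1-en-1-yl]-2,3-dihydro-1-benzofuran | COc1cc([C@H]2Oc3c(OC)cc(CBr)cc3[C@@H]2/C=C/C)ccc1O[Si](C(C)C)(C(C)C)C(C)C | intermediate
15 | (R)-4-benzyl-1,3-oxazolidin-2-one | O=C1N[C@H](Cc2ccccc2)CO1 | starting material
16 | methyl 4-chloro-4-oxobutanoate | COC(=O)CCC(Cl)=O | starting material
17 | methyl 4-[(4R)-4-benzyl-2-oxo-1,3-oxazolidin-3-yl]-4-oxobutanoate | COC(=O)CCC(=O)N1[C@H](Cc2ccccc2)COC1=O | intermediate
18 | trimethylsilyl ether of 19 (same configuration) | COC(=O)C[C@@H]([C@@H](O[Si](C)(C)C)c1ccc(O[Si](C(C)C)(C(C)C)C(C)C)c(OC)c1)C(=O)N1[C@H](Cc2ccccc2)COC1=O | intermediate (not isolated)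
19 | methyl (3S)-4-[(4R)-4-benzyl-2-oxo-1,3-oxazolidin-3-yl]-3-[(R)-hydroxy[3-methoxy-4-(triisopropylsilyloxy)phenyl]methyl]-4-oxobutanoate | COC(=O)C[C@@H]([C@@H](O)c1ccc(O[Si](C(C)C)(C(C)C)C(C)C)c(OC)c1)C(=O)N1[C@H](Cc2ccccc2)COC1=O | intermediate
20 | tert-butyldimethylsilyl ether of 19 (same configuration) | COC(=O)C[C@@H]([C@@H](O[Si](C)(C)C(C)(C)C)c1ccc(O[Si](C(C)C)(C(C)C)C(C)C)c(OC)c1)C(=O)N1[C@H](Cc2ccccc2)COC1=O | intermediate
21 | methyl (3R)-3-[(R)-(tert-butyldimethylsilyloxy)[3-methoxy-4-(triisopropylsilyloxy)phenyl]methyl]-4-hydroxybutanoate | COC(=O)C[C@@H]([C@@H](O[Si](C)(C)C(C)(C)C)c1ccc(O[Si](C(C)C)(C(C)C)C(C)C)c(OC)c1)CO | intermediate (not isolated)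
22 | (4R)-4-[(R)-(tert-butyldimethylsilyloxy)[3-methoxy-4-(triisopropylsilyloxy)phenyl]methyl]oxolan-2-one | O=C1C[C@@H]([C@@H](O[Si](C)(C)C(C)(C)C)c2ccc(O[Si](C(C)C)(C(C)C)C(C)C)c(OC)c2)CO1 | intermediate
23 | (3R,4R)-lactone carrying the (2S,3S)-3-[(1E)-prop-1-enyl]dihydrobenzofuran-5-ylmethyl group at C3 (full name in step 14) | COc1cc([C@H]2Oc3c(OC)cc(C[C@H]4C(=O)OC[C@@H]4[C@@H](O[Si](C)(C)C(C)(C)C)c4ccc(O[Si](C(C)C)(C(C)C)C(C)C)c(OC)c4)cc3[C@@H]2/C=C/C)ccc1O[Si](C(C)C)(C(C)C)C(C)C | intermediate
24 | ozonide of 23 (5-methyl-1,2,4-trioxolan-3-yl group on benzofuran C3; trioxolane centres undefined) | COc1cc([C@H]2Oc3c(OC)cc(C[C@H]4C(=O)OC[C@@H]4[C@@H](O[Si](C)(C)C(C)(C)C)c4ccc(O[Si](C(C)C)(C(C)C)C(C)C)c(OC)c4)cc3[C@@H]2C5OC(C)OO5)ccc1O[Si](C(C)C)(C(C)C)C(C)C | intermediate (not isolated)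
25 | tris-silyl ether of the target with free C3 hydroxymethyl (full name in step 15) | COc1cc([C@H]2Oc3c(OC)cc(C[C@H]4C(=O)OC[C@@H]4[C@@H](O[Si](C)(C)C(C)(C)C)c4ccc(O[Si](C(C)C)(C(C)C)C(C)C)c(OC)c4)cc3[C@@H]2CO)ccc1O[Si](C(C)C)(C(C)C)C(C)C | intermediate
26 | (3R,4R)-4-[(R)-hydroxy(4-hydroxy-3-methoxyphenyl)methyl]-3-{[(2S,3R)-2-(4-hydroxy-3-methoxyphenyl)-3-(hydroxymethyl)-7-methoxy-2,3-dihydro-1-benzofuran-5-yl]methyl}oxolan-2-one | COc1cc([C@H]2Oc3c(OC)cc(C[C@H]4C(=O)OC[C@@H]4[C@@H](O)c4ccc(O)c(OC)c4)cc3[C@@H]2CO)ccc1O | target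

**Step count and risks**
Total step count: 16. Longest linear sequence: 11 steps (steps 1, 2, 3, 4, 6, 7, 8, 9, 14, 15, 16).

Most likely to fail:

1. Step 8. What may go wrong: metalation at the tertiary allylic C–H or on an arene in place of the benzylic OCH2 group, a competing [1,2]-shift, sluggish displacement of fluoride on the unactivated ring, or base-induced migration of the propenyl double bond into conjugation during the warm second stage. Fallback (the ring is activated by a temporary change of oxidation level and the two bond formations are separated): starting from 11, the rearrangement alone is run (n-BuLi, THF, −78 °C, cold NH4Cl quench) to give (1S,2S,3E)-2-[2-fluoro-5-(hydroxymethyl)-3-methoxyphenyl]-1-[3-methoxy-4-(triisopropylsilyloxy)phenyl]pent-3-en-1-ol F1. Selective oxidation of the primary benzylic alcohol (TEMPO cat., PhI(OAc)2, CH2Cl2, rt) gives 4-fluoro-3-[(1S,2S,3E)-1-hydroxy-1-[3-methoxy-4-(triisopropylsilyloxy)phenyl]pent-3-en-2-yl]-5-methoxybenzaldehyde F2, in which the formyl group para to fluorine allows ring closure under mild base (Cs2CO3, DMF, 40 °C) to (2S,3S)-7-methoxy-2-[3-methoxy-4-(triisopropylsilyloxy)phenyl]-3-[(1E)-prop-1-en-1-yl]-2,3-dihydro-1-benzofuran-5-carbaldehyde F3. Reduction (NaBH4, MeOH, 0 °C) returns to the route at 13.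

2. Step 11. What may go wrong: poor anti/syn or facial selectivity of the magnesium-mediated aldol with the succinate-derived imide and the electron-rich aldehyde, incomplete turnover, or lactonisation of the free aldol onto the methyl ester during desilylation. Fallback (acylation followed by reagent-controlled ketone reduction in place of the aldol): starting from 2, Pinnick oxidation (NaClO2, NaH2PO4, 2-methylbut-2-ene, t-BuOH/H2O) gives 3-methoxy-4-(triisopropylsilyloxy)benzoic acid F4, and (COCl)2 with catalytic DMF gives 3-methoxy-4-(triisopropylsilyloxy)benzoyl chloride F5. The lithium enolate of 17 (LiN(iPr)2, THF, −78 °C) is acylated by F5 on the face away from the benzyl group to give methyl (3S)-4-[(4R)-4-benzyl-2-oxo-1,3-oxazolidin-3-yl]-3-[3-methoxy-4-(triisopropylsilyloxy)benzoyl]-4-oxobutanoate F6. Corey–Bakshi–Shibata reduction of the aryl ketone ((S)-2-methyl-CBS-oxazaborolidine, BH3·SMe2, THF, −20 °C) should deliver the (R)-carbinol and returns to the route at 19.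

3. Step 15. What may go wrong: attack of ozone on the electron-rich silyloxyarene rings, epimerisation or β-elimination of the α-aryl aldehyde before reduction, or partial reduction of the lactone. Fallback (dihydroxylation and glycol cleavage in place of ozonolysis): starting from 23, Upjohn dihydroxylation (OsO4 cat., N-methylmorpholine N-oxide, acetone/H2O) gives the 3-(1,2-dihydroxypropyl) analogue of 23 as a mixture at the two new carbinol centres F7. Cleavage with NaIO4 (THF/H2O, 0 °C) gives the 3-formyl analogue of 23, (2S,3S) at the benzofuran F8, which is reduced at once (NaBH4, MeOH, −20 °C) and returns to the route at 25.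

**Further compounds**
F1 | step 8 | (1S,2S,3E)-2-[2-fluoro-5-(hydroxymethyl)-3-methoxyphenyl]-1-[3-methoxy-4-(triisopropylsilyloxy)phenyl]pent-3-en-1-ol | COc1cc([C@@H](O)[C@@H](/C=C/C)c2cc(CO)cc(OC)c2F)ccc1O[Si](C(C)C)(C(C)C)C(C)C
F2 | step 8 | 4-fluoro-3-[(1S,2S,3E)-1-hydroxy-1-[3-methoxy-4-(triisopropylsilyloxy)phenyl]pent-3-en-2-yl]-5-methoxybenzaldehyde | COc1cc([C@@H](O)[C@@H](/C=C/C)c2cc(C=O)cc(OC)c2F)ccc1O[Si](C(C)C)(C(C)C)C(C)C
F3 | step 8 | (2S,3S)-7-methoxy-2-[3-methoxy-4-(triisopropylsilyloxy)phenyl]-3-[(1E)-prop-1-en-1-yl]-2,3-dihydro-1-benzofuran-5-carbaldehyde | COc1cc([C@H]2Oc3c(OC)cc(C=O)cc3[C@@H]2/C=C/C)ccc1O[Si](C(C)C)(C(C)C)C(C)C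
F4 | step 11 | 3-methoxy-4-(triisopropylsilyloxy)benzoic acid | COc1cc(C(=O)O)ccc1O[Si](C(C)C)(C(C)C)C(C)C
F5 | step 11 | 3-methoxy-4-(triisopropylsilyloxy)benzoyl chloride | COc1cc(C(=O)Cl)ccc1O[Si](C(C)C)(C(C)C)C(C)C
F6 | step 11 | methyl (3S)-4-[(4R)-4-benzyl-2-oxo-1,3-oxazolidin-3-yl]-3-[3-methoxy-4-(triisopropylsilyloxy)benzoyl]-4-oxobutanoate | COC(=O)C[C@@H](C(=O)c1ccc(O[Si](C(C)C)(C(C)C)C(C)C)c(OC)c1)C(=O)N1[C@H](Cc2ccccc2)COC1=O
F7 | step 15 | 3-(1,2-dihydroxypropyl) analogue of 23 (two new carbinol centres undefined, other centres as in 23) | COc1cc([C@H]2Oc3c(OC)cc(C[C@H]4C(=O)OC[C@@H]4[C@@H](O[Si](C)(C)C(C)(C)C)c4ccc(O[Si](C(C)C)(C(C)C)C(C)C)c(OC)c4)cc3[C@@H]2C(O)C(C)O)ccc1O[Si](C(C)C)(C(C)C)C(C)C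
F8 | step 15 | 3-formyl analogue of 23 ((2S,3S) at the benzofuran, other centres as in 23) | COc1cc([C@H]2Oc3c(OC)cc(C[C@H]4C(=O)OC[C@@H]4[C@@H](O[Si](C)(C)C(C)(C)C)c4ccc(O[Si](C(C)C)(C(C)C)C(C)C)c(OC)c4)cc3[C@@H]2C=O)ccc1O[Si](C(C)C)(C(C)C)C(C)C
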